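The route cuts the C4–C4a bond of the acetyl-bearing chromene (ring A) back to an aryl 1,1-dimethylpropargyl ether whose alkyne terminus carries iodine. One gold-catalysed cycloisomerisation closes the pyran ring at C4a, the arene carbon flanked by O1 and the acetyl-chelated C5 hydroxyl. The same step moves iodine from the future C4 to C3, the branching carbon next to the C2 gem-dimethyl group. The resulting 3-iodochromene is joined to a vinylarene by an enantioselective nickel hydride hydroalkenylation that sets the (S)-centre. The second pyran ring (ring B) is closed last on an aryl propargyl ether whose two ortho positions are equivalent.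

Key step: step 3

Numbering used: ring A is the acetyl-bearing chromene (O1, C2, C3, C4, C4a, C5 to C8, C8a), ring B is the dimethoxychromene, and C1'' is the stereocentre.
Assumption: whichever bis(oxazoline) enantiomer delivers the (S)-centre is used in step 5. Both ligand antipodes are commercial, so the sense of induction can be matched to the target.

Step 1
Reactants: 1 1-(2,4-dihydroxy-6-methoxyphenyl)ethan-1-one; 2 3-chloro-3-methylbut-1-yne
Product: 3 1-{2-hydroxy-6-methoxy-4-[(2-methylbut-3-yn-2-yl)oxy]phenyl}ethan-1-one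
Conditions: DBU, CuCl2·2H2O (cat.), MeCN, 0 °C
Reagents that add atoms: none
Why: Copper-catalysed propargylic etherification (copper allenylidene pathway) alkylates only the free, more acidic C4 hydroxyl, because the C2 hydroxyl is held in the hydrogen bond to the acetyl group.

Step 2
Reactants: 3 1-{2-hydroxy-6-methoxy-4-[(2-methylbut-3-yn-2-yl)oxy]phenyl}ethan-1-one
Product: 4 1-{2-hydroxy-4-[(4-iodo-2-methylbut-3-yn-2-yl)oxy]-6-methoxyphenyl}ethan-1-one
Conditions: NIS, AgNO3 (cat.), acetone, rt, dark
Reagents that add atoms: N-iodosuccinimide, O=C1CCC(=O)N1I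
Why: Silver-catalysed electrophilic iodination of the terminal alkyne C–H (via the silver acetylide) should be faster under neutral conditions than iodination of the acetyl-deactivated arene.

Step 3
Reactants: 4 1-{2-hydroxy-4-[(4-iodo-2-methylbut-3-yn-2-yl)oxy]-6-methoxyphenyl}ethan-1-one
Product: 6 1-(5-hydroxy-3-iodo-7-methoxy-2,2-dimethyl-2H-chromen-6-yl)ethan-1-one, via gold vinylidene 5 (not isolated)
Conditions: Au(IPr)NTf2 (5 mol %; IPr = 1,3-bis(2,6-diisopropylphenyl)imidazol-2-ylidene), 1,4-dioxane, 60 °C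
Reagents that add atoms: none
Why: Au(IPr)NTf2 binds the iodoalkyne and a 1,2-iodine shift gives gold vinylidene 5, whose electrophilic terminal carbon (future C4) is attacked by arene carbon C4a; rearomatisation and protodeauration then release 6. The closest known reaction type is the gold-catalysed cycloisomerisation of aryl 3-iodopropargyl ethers to 3-iodo-2H-chromenes (and of haloalkynyl biaryls to halophenanthrenes). The pyran ring closes in a formal 6-endo mode by Friedel–Crafts attack on the vinylidene carbon, helped by the Thorpe–Ingold effect of the C2 gem-dimethyl group. No stereocentre is formed. Two selectivities are needed: attack at C4a and not at the carbon between O1 and the methoxy group, secured by the bond fixation of the acetyl–hydroxyl chelate (the bias that also sends halogenation and Claisen shifts ortho to a chelated hydroxyl), and iodine migration before ring closure, favoured by the strongly donating carbene ligand over direct attack, which would leave iodine on C4. The temperature is kept below the onset of the thermal propargyl Claisen rearrangement.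

Step 4
Reactants: 7 4-hydroxy-2,6-dimethoxybenzaldehyde
Product: 8 4-ethenyl-3,5-dimethoxyphenol
Conditions: Ph3PCH3Br, KOtBu (excess), THF, 0 °C to rt
Reagents that add atoms: methyltriphenylphosphonium bromide, C[P+](c1ccccc1)(c1ccccc1)c1ccccc1.[Br-]
Why: Wittig methylenation, in which the excess ylide first deprotonates the phenol and then converts the aldehyde into the terminal alkene.

Step 5
Reactants: 6 1-(5-hydroxy-3-iodo-7-methoxy-2,2-dimethyl-2H-chromen-6-yl)ethan-1-one; 8 4-ethenyl-3,5-dimethoxyphenol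
Product: 9 1-{5-hydroxy-3-[(1S)-1-(4-hydroxy-2,6-dimethoxyphenyl)ethyl]-7-methoxy-2,2-dimethyl-2H-chromen-6-yl}ethan-1-one
Conditions: NiI2·xH2O (10 mol %), Bn-BOX (12 mol %; 2,2'-(propane-2,2-diyl)bis(4-benzyl-4,5-dihydro-1,3-oxazole), the antipode that gives (S)-9), (MeO)2MeSiH (excess), KF, DMA, rt, aqueous work-up
Reagents that add atoms: none
Why: In this nickel hydride catalysed enantioselective hydroalkenylation of a vinylarene with an alkenyl halide, Markovnikov insertion of 8 into Ni–H gives a benzylic nickel species that couples with alkenyl iodide 6, the C2-symmetric bis(oxazoline) ligand on nickel decides which face of the benzylic carbon bonds to C3 and so sets the (S)-centre, and the absence of any other reactive alkene or alkyne in 6 and 8 secures chemoselectivity.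

Step 6
Reactants: 9 1-{5-hydroxy-3-[(1S)-1-(4-hydroxy-2,6-dimethoxyphenyl)ethyl]-7-methoxy-2,2-dimethyl-2H-chromen-6-yl}ethan-1-one; 2 3-chloro-3-methylbut-1-yne
Product: 10 1-{3-[(1S)-1-{2,6-dimethoxy-4-[(2-methylbut-3-yn-2-yl)oxy]phenyl}ethyl]-5-hydroxy-7-methoxy-2,2-dimethyl-2H-chromen-6-yl}ethan-1-one
Conditions: DBU, CuCl2·2H2O (cat.), MeCN, 0 °C
Reagents that add atoms: none
Why: In the same copper-catalysed propargylic etherification as in step 1, the unhindered hydroxyl of the dimethoxyaryl ring reacts, the acetyl-chelated C5 hydroxyl of ring A stays untouched and the mild base cannot epimerise C1''.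

Step 7
Reactants: 10 1-{3-[(1S)-1-{2,6-dimethoxy-4-[(2-methylbut-3-yn-2-yl)oxy]phenyl}ethyl]-5-hydroxy-7-methoxy-2,2-dimethyl-2H-chromen-6-yl}ethan-1-one
Product: 11 1-{3-[(1S)-1-(5,7-dimethoxy-2,2-dimethyl-2H-chromen-6-yl)ethyl]-5-hydroxy-7-methoxy-2,2-dimethyl-2H-chromen-6-yl}ethan-1-one
Conditions: Au(PPh3)NTf2 (2 mol %), CH2Cl2, rt
Reagents that add atoms: none
Why: In this gold-catalysed 6-endo-dig hydroarylation of an aryl propargyl ether, the two ortho carbons of the dimethoxyaryl ring are interchanged by rotation about the C1''–aryl bond, so only one chromene can form, and the neutral conditions leave the benzylic stereocentre untouched.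

Compound list
1 | 1-(2,4-dihydroxy-6-methoxyphenyl)ethan-1-one | CC(=O)c1c(O)cc(O)cc1OC | starting material
2 | 3-chloro-3-methylbut-1-yne | C#CC(C)(C)Cl | starting material
3 | 1-{2-hydroxy-6-methoxy-4-[(2-methylbut-3-yn-2-yl)oxy]phenyl}ethan-1-one | CC(=O)c1c(O)cc(OC(C)(C)C#C)cc1OC | intermediate
4 | 1-{2-hydroxy-4-[(4-iodo-2-methylbut-3-yn-2-yl)oxy]-6-methoxyphenyl}ethan-1-one | CC(=O)c1c(O)cc(OC(C)(C)C#CI)cc1OC | intermediate
5 | gold vinylidene cation (IPr)Au=C=C(I)–CMe2–OAr (not isolated) | CC(=O)c1c(O)cc(OC(C)(C)C(I)=C=[Au]c2n(-c3c(C(C)C)cccc3C(C)C)cc[n+]2-c2c(C(C)C)cccc2C(C)C)cc1OC | intermediate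
6 | 1-(5-hydroxy-3-iodo-7-methoxy-2,2-dimethyl-2H-chromen-6-yl)ethan-1-one | COc1cc2c(c(O)c1C(C)=O)C=C(I)C(C)(C)O2 | intermediate
7 | 4-hydroxy-2,6-dimethoxybenzaldehyde | COc1cc(O)cc(OC)c1C=O | starting material
8 | 4-ethenyl-3,5-dimethoxyphenol | C=Cc1c(OC)cc(O)cc1OC | intermediate
9 | 1-{5-hydroxy-3-[(1S)-1-(4-hydroxy-2,6-dimethoxyphenyl)ethyl]-7-methoxy-2,2-dimethyl-2H-chromen-6-yl}ethan-1-one | COc1cc2c(c(O)c1C(C)=O)C=C([C@H](C)c1c(OC)cc(O)cc1OC)C(C)(C)O2 | intermediate
10 | 1-{3-[(1S)-1-{2,6-dimethoxy-4-[(2-methylbut-3-yn-2-yl)oxy]phenyl}ethyl]-5-hydroxy-7-methoxy-2,2-dimethyl-2H-chromen-6-yl}ethan-1-one | COc1cc2c(c(O)c1C(C)=O)C=C([C@H](C)c1c(OC)cc(OC(C)(C)C#C)cc1OC)C(C)(C)O2 | intermediate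
11 | 1-{3-[(1S)-1-(5,7-dimethoxy-2,2-dimethyl-2H-chromen-6-yl)ethyl]-5-hydroxy-7-methoxy-2,2-dimethyl-2H-chromen-6-yl}ethan-1-one | COc1cc2c(c(O)c1C(C)=O)C=C([C@H](C)c1c(OC)cc3c(c1OC)C=CC(C)(C)O3)C(C)(C)O2 | target

Total step count: 7. Longest linear sequence: 6 steps (1, 2, 3, 5, 6, 7).

Steps most likely to fail

Step 5. Bond formation between two hindered carbons may be slow, so that hydrodehalogenation of the alkenyl iodide, oligomerisation of the vinylphenol or poor facial selectivity takes over.
- The fallback sets out from 8 (with 6 as partner) and comes back at 9.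
- Phenol 8 is silylated (TBSCl, imidazole) to tert-butyl(4-ethenyl-3,5-dimethoxyphenoxy)dimethylsilane F1.
- Copper-catalysed asymmetric Markovnikov hydroboration (CuCl, NaOtBu, the DTBM-SEGPHOS antipode that gives the (R)-product, HBpin) gives the (R)-benzylic pinacol boronic ester F2.
- A stereoretentive Suzuki–Miyaura coupling with 6 (Pd2(dba)3, PPh3, Ag2O, THF, 70 °C) gives the tert-butyldimethylsilyl ether of 9 F3.
- TBAF then releases 9.

Step 3. Direct ring closure may outrun the iodine shift, closure may occur at the wrong ortho carbon, or the tertiary aryl ether may ionise.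
- The fallback sets out from 3 and comes back at 9.
- Plain gold-catalysed 6-endo-dig hydroarylation of the terminal alkyne (Au(PPh3)NTf2, CH2Cl2) closes the same C4–C4a bond and gives 1-(5-hydroxy-7-methoxy-2,2-dimethyl-2H-chromen-6-yl)ethan-1-one F4.
- NBS in aqueous acetone adds across the electron-rich C3–C4 alkene to give the trans-bromohydrin F5.
- Acid-catalysed dehydration (TsOH, toluene) through the stabilised C4 cation gives the 3-bromochromene F6, which takes the place of 6 in step 5.

Step 2. Electrophilic iodination of the activated arene may compete with iodination of the alkyne C–H.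
- The fallback sets out from 3 and comes back at 4.
- The chelated hydroxyl is acetylated (Ac2O, pyridine, DMAP) to lower the ring nucleophilicity, giving 2-acetyl-3-methoxy-5-[(2-methylbut-3-yn-2-yl)oxy]phenyl acetate F7.
- NIS and AgNO3 then give the iodoalkyne acetate F8.
- Mild methanolysis (K2CO3, MeOH, 0 °C) returns 4.

Further compounds
F1 | step 5 | tert-butyl(4-ethenyl-3,5-dimethoxyphenoxy)dimethylsilane | C=Cc1c(OC)cc(O[Si](C)(C)C(C)(C)C)cc1OC
F2 | step 5 | tert-butyl{3,5-dimethoxy-4-[(1R)-1-(4,4,5,5-tetramethyl-1,3,2-dioxaborolan-2-yl)ethyl]phenoxy}dimethylsilane | CC1(C)OB(OC1(C)C)[C@H](C)c1c(OC)cc(O[Si](C)(C)C(C)(C)C)cc1OC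
F3 | step 5 | 1-{3-[(1S)-1-(4-{[tert-butyl(dimethyl)silyl]oxy}-2,6-dimethoxyphenyl)ethyl]-5-hydroxy-7-methoxy-2,2-dimethyl-2H-chromen-6-yl}ethan-1-one | COc1cc2c(c(O)c1C(C)=O)C=C([C@H](C)c1c(OC)cc(O[Si](C)(C)C(C)(C)C)cc1OC)C(C)(C)O2
F4 | step 3 | 1-(5-hydroxy-7-methoxy-2,2-dimethyl-2H-chromen-6-yl)ethan-1-one | COc1cc2c(c(O)c1C(C)=O)C=CC(C)(C)O2
F5 | step 3 | 1-(trans-3-bromo-4,5-dihydroxy-7-methoxy-2,2-dimethylchroman-6-yl)ethan-1-one (racemic, one enantiomer drawn) | COc1cc2c(c(O)c1C(C)=O)[C@H](O)[C@@H](Br)C(C)(C)O2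
F6 | step 3 | 1-(3-bromo-5-hydroxy-7-methoxy-2,2-dimethyl-2H-chromen-6-yl)ethan-1-one | COc1cc2c(c(O)c1C(C)=O)C=C(Br)C(C)(C)O2
F7 | step 2 | 2-acetyl-3-methoxy-5-[(2-methylbut-3-yn-2-yl)oxy]phenyl acetate | CC(=O)Oc1cc(OC(C)(C)C#C)cc(OC)c1C(C)=O
F8 | step 2 | 2-acetyl-5-[(4-iodo-2-methylbut-3-yn-2-yl)oxy]-3-methoxyphenyl acetate | CC(=O)Oc1cc(OC(C)(C)C#CI)cc(OC)c1C(C)=O
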